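**Retrosynthetic overview**

1. Locants used in the prose (systematic names keep their own): C12 lactone C=O, C11 its α-carbon, C13 the exocyclic CH2, C7 the ring carbon on C11, C8 the lactone O–CH, C9 the isovalerate carbon, C10 the quaternary ether carbon (methyl C14), C1–C3 the CH2 chain, C4 the CHCH3 carbon (methyl C15), C5 the ether methine, C6 the CH2 between C5 and C7; ring A = oxepane O–C5–C6–C7–C8–C9–C10, ring B = oxepane O–C5–C4–C3–C2–C1–C10.
2. Late stage: isovalerate by acylation, C13 by Eschenmoser methylenation, the lactone (C8–O) together with C9–OH by epoxy-acid lactonisation of a C8=C9 alkene, C7–C11 by Johnson–Claisen rearrangement from a C9 allylic alcohol; this leads back to a simple bicyclic alkene.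
3. Key disconnection: C6–C7 and O–C10 together. Enabling feature: in ring A the ring oxygen sits on C5 with C6 next to it, and C7 and C10 are the 1,4-termini of the C7–C8–C9–C10 unit, whose vicinal C8/C9 oxygens mark a former alkene. Ring A is therefore the formal (4+3) adduct of a C6–C5=O keto-carbene and a C7=C8–C9=C10 diene (cyclopropanation, then retro-Claisen shift); the C4–C1 chain that already joins C5 to C10 makes the event intramolecular, so the same O–C10 bond closes ring B.
4. Precursor: an acyclic diazoketone; C1–C5, C8–C10, C14 and C15 come from geranyl acetate (C4 set by asymmetric hydrogenation), C7 from a Wittig methylene, C6 from diazomethane.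
5. Ring order: rings A and B (and with them the ten-membered carbocycle) in step 8; the lactone ring in step 14.

Key step: step 8

Remark: the S sense of the hydrogenation in step 3 is assumed to follow that of tiglic acid with the same catalyst; the ligand antipode would be used if it did not.

**Route**

Step 1
Reactants: 1 geranyl acetate
Product: 2 (2E,6E)-8-hydroxy-3,7-dimethylocta-2,6-dien-1-yl acetate
Conditions: SeO2 (cat.), t-BuOOH, salicylic acid (cat.), CH2Cl2, rt
Reagents that add atoms: tert-butyl hydroperoxide, CC(C)(C)OO (the oxygen is relayed by the SeO2 catalyst)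
Why: Riley allylic oxidation (ene reaction, then [2,3]-shift) should hydroxylate the E-methyl group of the electron-richer terminal alkene and spare the allylic acetate alkene.

Step 2
Reactants: 2 (2E,6E)-8-hydroxy-3,7-dimethylocta-2,6-dien-1-yl acetate
Product: 4 (2E,6E)-8-acetoxy-2,6-dimethylocta-2,6-dienoic acid, via aldehyde 3 (not isolated)
Conditions: TEMPO (cat.), PhI(OAc)2, CH2Cl2, rt; then NaClO2, NaH2PO4, 2-methyl-2-butene, t-BuOH/H2O, rt
Reagents that add atoms: sodium chlorite, [Na+].[O-]Cl=O
Why: Oxoammonium oxidation to the enal and Pinnick oxidation in the same flask should give the (E)-2-methyl-2-enoic acid with both alkene geometries intact.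

Step 3
Reactants: 4 (2E,6E)-8-acetoxy-2,6-dimethylocta-2,6-dienoic acid
Product: 5 (2S,6E)-8-acetoxy-2,6-dimethyloct-6-enoic acid
Conditions: Ru(OAc)2[(S)-H8-BINAP] (cat.), H2 (4 atm), MeOH, rt
Reagents that add atoms: none
Why: Carboxylate-directed asymmetric hydrogenation of a tiglic-acid-type 2-methyl-2-enoic acid should set C4 as S (ligand control) while the non-coordinating allylic acetate alkene stays untouched.

Step 4
Reactants: 5 (2S,6E)-8-acetoxy-2,6-dimethyloct-6-enoic acid
Product: 6 (2S,6E)-8-hydroxy-2,6-dimethyloct-6-enoic acid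
Conditions: LiOH, THF/H2O, rt; then aq. HCl to pH 3
Reagents that add atoms: none
Why: Acetate saponification frees the allylic alcohol, and C4 is safe because the neighbouring carboxylate does not enolise.

Step 5
Reactants: 6 (2S,6E)-8-hydroxy-2,6-dimethyloct-6-enoic acid
Product: 7 (2S,6E)-2,6-dimethyl-8-oxooct-6-enoic acid
Conditions: TEMPO (cat.), PhI(OAc)2, CH2Cl2, rt
Reagents that add atoms: none
Why: TEMPO/PhI(OAc)2 oxidation of the allylic alcohol should stop at the stable (E)-enal in the presence of the free acid.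

Step 6
Reactants: 7 (2S,6E)-2,6-dimethyl-8-oxooct-6-enoic acid
Product: 8 (2S,6E)-2,6-dimethylnona-6,8-dienoic acid
Conditions: Ph3PCH3Br, KN(SiMe3)2 (excess), THF, 0 °C to rt; then aq. HCl
Reagents that add atoms: methyltriphenylphosphonium bromide, C[P+](c1ccccc1)(c1ccccc1)c1ccccc1.[Br-]
Why: Wittig methylenation of the enal, run on the potassium carboxylate so that C4 cannot epimerise, should give the terminal (E)-1,3-diene.

Step 7
Reactants: 8 (2S,6E)-2,6-dimethylnona-6,8-dienoic acid
Product: 10 (3S,7E)-1-diazo-3,7-dimethyldeca-7,9-dien-2-one, via mixed anhydride 9 (not isolated)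
Conditions: i-BuOCOCl, N-methylmorpholine, THF, −20 °C; then CH2N2, Et2O, 0 °C
Reagents that add atoms: diazomethane, C=[N+]=[N-]
Why: Acylation of diazomethane by the mixed carbonic anhydride (first stage of the Arndt–Eistert sequence) should give the terminal diazoketone without a base strong enough to epimerise C4.

Step 8
Reactants: 10 (3S,7E)-1-diazo-3,7-dimethyldeca-7,9-dien-2-one
Product: 12 (1R,7S)-1,7-dimethyl-11-oxabicyclo[4.4.1]undeca-2,5-diene, via cyclopropyl ketone 11 (not isolated)
Conditions: Cu(MeCN)4PF6 (5 mol %), ClCH2CH2Cl, 80 °C, 10 added by syringe pump (final 2 mM), then 80 °C until 11 is consumed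
Reagents that add atoms: none
Why: Proposed new method: the copper carbenoid formed from 10 should add to the terminal C7=C8 bond of the tethered diene (C6–C7 and C6–C8 formed) to give cis-acyl-vinylcyclopropane 11, in which the tether holds the C5=O and C9=C10 π-bonds in the boat array of a retro-Claisen [3,3] shift that forms O–C10 and breaks C6–C8; the closest known reactions are the copper- or rhodium-catalysed macrocyclising cyclopropanation of diazo carbonyl compounds and the retro-Claisen rearrangement of cis-2-vinylcyclopropyl aldehydes and ketones to 2,5-dihydrooxepines, which have not been run in tandem across a tether that joins the acyl carbon to the vinyl terminus. Ring A (O–C5–C6–C7–C8–C9–C10) is closed in a formal (4+3) manner, C6–C7 by [2+1] carbenoid addition (which also closes the ten-membered carbocycle) and O–C10 by the sigmatropic shift, and ring B (O–C5–C4–C3–C2–C1–C10) is closed by the same O–C10 bond as a seven-membered ring through the boat transition state. C10 is the only new stereocentre that survives and is controlled by C4: allylic 1,3-strain keeps C4–H syn to C6 and the C4 methyl group on the outer face of the forming ring B, which fixes the diene face attacked, while a simple model of the boat shows that the tether can only span to the E position at C10 with the methyl group inside, so the E geometry of C9=C10 is essential. The step needs site selectivity for C7=C8 over C9=C10 (secured by the unhindered, most nucleophilic diene terminus), cyclopropanation in preference to 1,5 C–H insertion at C2 and to dimerisation (copper instead of rhodium, slow addition at high dilution) and the cis acyl/vinyl arrangement (enforced by the tether). The shift should be driven by release of the cyclopropane strain and of the strain of the (E)-cyclononene ring of 11, and C7 is deliberately left unsubstituted because a substituent there would be forced into the hindered inside position of the boat.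

Step 9
Reactants: 12 (1R,7S)-1,7-dimethyl-11-oxabicyclo[4.4.1]undeca-2,5-diene
Product: 13 (1R,6R,7S)-1,7-dimethyl-11-oxabicyclo[4.4.1]undec-2-ene
Conditions: Mn(dpm)3 (cat.), PhSiH3, t-BuOOH, i-PrOH, rt
Reagents that add atoms: none
Why: Metal-hydride hydrogen-atom-transfer hydrogenation should reduce only the electron-rich trisubstituted bridgehead enol ether (through the tertiary α-oxy radical at C5) and spare the 1,2-disubstituted C8=C9 alkene, the C5 configuration being dictated by the bicyclic frame.

Step 10
Reactants: 13 (1R,6R,7S)-1,7-dimethyl-11-oxabicyclo[4.4.1]undec-2-ene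
Product: 14 (1R,2S,3S,6R,7S)-2,3-epoxy-1,7-dimethyl-11-oxabicyclo[4.4.1]undecane
Conditions: mCPBA, NaHCO3, CH2Cl2, 0 °C
Reagents that add atoms: mCPBA, OOC(=O)c1cccc(Cl)c1
Why: Prilezhaev epoxidation should take place on the exo face of C8=C9, the face of ring A turned away from the C1–C4 bridge.

Step 11
Reactants: 14 (1R,2S,3S,6R,7S)-2,3-epoxy-1,7-dimethyl-11-oxabicyclo[4.4.1]undecane
Product: 15 (1R,2S,6R,7S)-1,7-dimethyl-11-oxabicyclo[4.4.1]undec-3-en-2-ol
Conditions: Et2AlCl, lithium 2,2,6,6-tetramethylpiperidide, toluene, 0 °C to rt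
Reagents that add atoms: none
Why: Aluminium-amide-mediated syn β-elimination of the epoxide can only remove a C7 proton because C10 is quaternary, so the allylic alcohol should keep its oxygen on C9 on the exo face.

Step 12
Reactants: 15 (1R,2S,6R,7S)-1,7-dimethyl-11-oxabicyclo[4.4.1]undec-3-en-2-ol
Product: 17 ethyl 2-[(1R,4R,6R,7S)-1,7-dimethyl-11-oxabicyclo[4.4.1]undec-2-en-4-yl]acetate, via ketene acetal 16 (not isolated)
Conditions: CH3C(OEt)3, EtCO2H (cat.), xylene, 140 °C, EtOH distilled off
Reagents that add atoms: triethyl orthoacetate, CCOC(C)(OCC)OCC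
Why: The Johnson–Claisen rearrangement should transfer the exo C9–O bond suprafacially into an exo C7–C11 bond, which sets C7 and restores the C8=C9 alkene.

Step 13
Reactants: 17 ethyl 2-[(1R,4R,6R,7S)-1,7-dimethyl-11-oxabicyclo[4.4.1]undec-2-en-4-yl]acetate
Product: 18 2-[(1R,4R,6R,7S)-1,7-dimethyl-11-oxabicyclo[4.4.1]undec-2-en-4-yl]acetic acid
Conditions: LiOH, THF/MeOH/H2O, rt; then aq. HCl
Reagents that add atoms: lithium hydroxide, [Li+].[OH-] (its oxygen ends in the carboxyl group)
Why: Plain ester saponification, with nothing else in the molecule sensitive to base.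

Step 14
Reactants: 18 2-[(1R,4R,6R,7S)-1,7-dimethyl-11-oxabicyclo[4.4.1]undec-2-en-4-yl]acetic acid
Product: 20 (4S,5R,7R,8R,9S,10R)-5,10-epoxy-9-hydroxygermacran-12,8-olide, via epoxy acid 19 (not isolated)
Conditions: mCPBA, CH2Cl2, 0 °C to rt; then CSA (cat.)
Reagents that add atoms: mCPBA, OOC(=O)c1cccc(Cl)c1
Why: Exo epoxidation of the γ,δ-unsaturated acid followed by acid-promoted 5-exo anti opening at C8 by the carboxyl group (epoxy-acid lactonisation) should give the trans-fused lactone with inversion at C8 and the C9 hydroxyl retained on the exo face, attack at neopentyl C9 being disfavoured.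

Step 15
Reactants: 20 (4S,5R,7R,8R,9S,10R)-5,10-epoxy-9-hydroxygermacran-12,8-olide
Product: 23 (4S,5R,7R,8R,9S,10R)-5,10-epoxy-9-hydroxygermacr-11(13)-en-12,8-olide, via Mannich base 21 (not isolated), via ammonium iodide 22 (not isolated)
Conditions: LiN(iPr)2 (2.2 equiv), THF, −78 °C, then CH2=NMe2 I, −78 °C to rt; MeI, MeOH, rt; NaHCO3, CH2Cl2/H2O, rt
Reagents that add atoms: N,N-dimethylmethyleneiminium iodide (Eschenmoser's salt), C=[N+](C)C.[I-]
Why: α-Aminomethylation of the lactone enolate (the C9 hydroxyl carried as its alkoxide), N-methylation and Hofmann-type elimination should install the exocyclic methylene and erase the transient C11 stereocentre.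

Step 16
Reactants: 23 (4S,5R,7R,8R,9S,10R)-5,10-epoxy-9-hydroxygermacr-11(13)-en-12,8-olide
Product: 24 (4S,5R,7R,8R,9S,10R)-5,10-epoxy-9-(3-methylbutanoyloxy)germacr-11(13)-en-12,8-olide (CNP0274454.1)
Conditions: 3-methylbutanoyl chloride, Et3N, DMAP (cat.), CH2Cl2, 0 °C to rt
Reagents that add atoms: 3-methylbutanoyl chloride, CC(C)CC(=O)Cl
Why: DMAP-catalysed acylation of the hindered secondary C9 alcohol completes the target without touching a stereocentre.

**Compound list**

1 | geranyl acetate, (2E)-3,7-dimethylocta-2,6-dien-1-yl acetate | CC(C)=CCC/C(C)=C/COC(C)=O | starting material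
2 | (2E,6E)-8-hydroxy-3,7-dimethylocta-2,6-dien-1-yl acetate | OC/C(C)=C/CC/C(C)=C/COC(C)=O | intermediate
3 | (2E,6E)-3,7-dimethyl-8-oxoocta-2,6-dien-1-yl acetate | O=C/C(C)=C/CC/C(C)=C/COC(C)=O | intermediate
4 | (2E,6E)-8-acetoxy-2,6-dimethylocta-2,6-dienoic acid | OC(=O)/C(C)=C/CC/C(C)=C/COC(C)=O | intermediate
5 | (2S,6E)-8-acetoxy-2,6-dimethyloct-6-enoic acid | OC(=O)[C@@H](C)CCC/C(C)=C/COC(C)=O | intermediate
6 | (2S,6E)-8-hydroxy-2,6-dimethyloct-6-enoic acid | OC(=O)[C@@H](C)CCC/C(C)=C/CO | intermediate
7 | (2S,6E)-2,6-dimethyl-8-oxooct-6-enoic acid | OC(=O)[C@@H](C)CCC/C(C)=C/C=O | intermediate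
8 | (2S,6E)-2,6-dimethylnona-6,8-dienoic acid | OC(=O)[C@@H](C)CCC/C(C)=C/C=C | intermediate
9 | (2S,6E)-2,6-dimethylnona-6,8-dienoic 2-methylpropyl carbonic anhydride | CC(C)COC(=O)OC(=O)[C@@H](C)CCC/C(C)=C/C=C | intermediate
10 | (3S,7E)-1-diazo-3,7-dimethyldeca-7,9-dien-2-one | [N-]=[N+]=CC(=O)[C@@H](C)CCC/C(C)=C/C=C | intermediate
11 | (1R,3S,7E,9R)-3,7-dimethylbicyclo[7.1.0]dec-7-en-2-one | C[C@H]1CCC/C(C)=C/[C@H]2C[C@H]2C1=O | intermediate
12 | (1R,7S)-1,7-dimethyl-11-oxabicyclo[4.4.1]undeca-2,5-diene | C[C@H]1CCC[C@]2(C)C=CCC=C1O2 | intermediate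
13 | (1R,6R,7S)-1,7-dimethyl-11-oxabicyclo[4.4.1]undec-2-ene | C[C@H]1CCC[C@]2(C)C=CCC[C@H]1O2 | intermediate
14 | (1R,2S,3S,6R,7S)-2,3-epoxy-1,7-dimethyl-11-oxabicyclo[4.4.1]undecane (exo epoxide) | C[C@H]1CCC[C@]2(C)[C@H]3O[C@H]3CC[C@H]1O2 | intermediate
15 | (1R,2S,6R,7S)-1,7-dimethyl-11-oxabicyclo[4.4.1]undec-3-en-2-ol | C[C@H]1CCC[C@]2(C)[C@@H](O)C=CC[C@H]1O2 | intermediate
16 | (1R,2S,6R,7S)-2-[(1-ethoxyethenyl)oxy]-1,7-dimethyl-11-oxabicyclo[4.4.1]undec-3-ene | C[C@H]1CCC[C@]2(C)[C@@H](OC(=C)OCC)C=CC[C@H]1O2 | intermediate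
17 | ethyl 2-[(1R,4R,6R,7S)-1,7-dimethyl-11-oxabicyclo[4.4.1]undec-2-en-4-yl]acetate | C[C@H]1CCC[C@]2(C)C=C[C@@H](CC(=O)OCC)C[C@H]1O2 | intermediate
18 | 2-[(1R,4R,6R,7S)-1,7-dimethyl-11-oxabicyclo[4.4.1]undec-2-en-4-yl]acetic acid | C[C@H]1CCC[C@]2(C)C=C[C@@H](CC(=O)O)C[C@H]1O2 | intermediate
19 | 2-[(1R,2S,3S,4R,6R,7S)-2,3-epoxy-1,7-dimethyl-11-oxabicyclo[4.4.1]undecan-4-yl]acetic acid | C[C@H]1CCC[C@]2(C)[C@H]3O[C@H]3[C@@H](CC(=O)O)C[C@H]1O2 | intermediate
20 | (4S,5R,7R,8R,9S,10R)-5,10-epoxy-9-hydroxygermacran-12,8-olide | O=C1C[C@H]2C[C@H]3O[C@](C)(CCC[C@@H]3C)[C@@H](O)[C@@H]2O1 | intermediate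
21 | 11-(dimethylaminomethyl) derivative of 20 (aminomethyl group drawn trans to C6; C11 configuration immaterial) | O=C1[C@H](CN(C)C)[C@H]2C[C@H]3O[C@](C)(CCC[C@@H]3C)[C@@H](O)[C@@H]2O1 | intermediate
22 | N-methyl ammonium iodide of 21 | O=C1[C@H](C[N+](C)(C)C)[C@H]2C[C@H]3O[C@](C)(CCC[C@@H]3C)[C@@H](O)[C@@H]2O1.[I-] | intermediate
23 | (4S,5R,7R,8R,9S,10R)-5,10-epoxy-9-hydroxygermacr-11(13)-en-12,8-olide | C=C1[C@H]2C[C@H]3O[C@](C)(CCC[C@@H]3C)[C@@H](O)[C@@H]2OC1=O | intermediate
24 | (4S,5R,7R,8R,9S,10R)-5,10-epoxy-9-(3-methylbutanoyloxy)germacr-11(13)-en-12,8-olide, CNP0274454.1 | C=C1C(=O)O[C@@H]2[C@@H]1C[C@H]1O[C@](C)(CCC[C@@H]1C)[C@H]2OC(=O)CC(C)C | target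

**Step count and risks**

Total steps: 16. Longest linear sequence: 16 steps (the route is linear from geranyl acetate).

Steps most likely to fail:

1. Step 8 (Proposed new method). The carbenoid may be lost to dimerisation or 1,5 C–H insertion before the ten-membered closure, may cyclopropanate the trisubstituted alkene or the wrong diene face relative to C4, or the rearrangement may stall at the cyclopropane. The fallback uses known chemistry only, closes ring B by an epoxy-alcohol cyclisation and ring A by metathesis, sets out from 6 and comes back at 13. Acid 6 is coupled with MeNHOMe·HCl (EDC·HCl, i-Pr2NEt, CH2Cl2) to give the Weinreb amide F1, and excess but-3-enylmagnesium bromide (THF, 0 °C) gives the hydroxy ketone F2. Sharpless asymmetric epoxidation of the allylic alcohol (Ti(OiPr)4, L-(+)-diethyl tartrate, t-BuOOH, 4 Å sieves, CH2Cl2, −20 °C) gives the (2S,3S)-epoxy alcohol F3. Felkin–Anh reduction of the α-methyl ketone with LiBH(s-Bu)3 (THF, −78 °C) gives the 5R carbinol, epoxy diol F4. CSA in CH2Cl2 at 0 °C then triggers 7-exo opening of the epoxide at tertiary C10 with inversion, which forms the O–C10 bond and gives the oxepane diol F5. PPh3, I2 and imidazole in hot toluene turn the vicinal diol into the vinyl group of the diene F6, and ring-closing metathesis with the second-generation Grubbs catalyst RuCl2(=CHPh)(H2IMes)(PCy3) (CH2Cl2, 40 °C) closes ring A at C8=C9 to give 13.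

2. Step 9. Chemoselectivity between the two alkenes may be lost (reduction or migration of C8=C9), or the C5 radical may fragment toward the ring-opened ketone. The fallback replaces radical hydrogen-atom transfer by a polar, ionic hydrogenation: Et3SiH with CF3CO2H in CH2Cl2 at −40 °C should protonate the enol ether at C6 and deliver hydride to the bridgehead C5 cation, which the disubstituted alkene cannot match. It sets out from 12 and comes back at 13 and makes no new compound.

3. Step 14. The epoxidation may show poor facial selectivity, or the carboxyl group may fail to reach C8 from the hindered endo face so that the epoxy acid opens elsewhere. The fallback sets C8 by SN2 inversion instead of by epoxide opening, sets out from 18 and comes back at 20. OsO4 (cat.) with N-methylmorpholine N-oxide (acetone/H2O) dihydroxylates the exo face, and the resulting cis γ-hydroxy acid closes spontaneously to the cis-fused hydroxy lactone F7. LiOH (THF/H2O) opens it, and careful acidification at 0 °C gives the dihydroxy acid F8. This is lactonised at once under Mitsunobu conditions (PPh3, diisopropyl azodicarboxylate, THF, 0 °C): the less hindered C8 hydroxyl is activated and displaced by the carboxylate with inversion, which gives 20.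

**Further compounds**

F1 | step 8 | (2S,6E)-8-hydroxy-N-methoxy-N,2,6-trimethyloct-6-enamide | CON(C)C(=O)[C@@H](C)CCC/C(C)=C/CO
F2 | step 8 | (6S,10E)-12-hydroxy-6,10-dimethyldodeca-1,10-dien-5-one | C=CCCC(=O)[C@@H](C)CCC/C(C)=C/CO
F3 | step 8 | (6S)-9-[(2S,3S)-3-(hydroxymethyl)-2-methyloxiran-2-yl]-6-methylnon-1-en-5-one | C=CCCC(=O)[C@@H](C)CCC[C@]1(C)O[C@H]1CO
F4 | step 8 | (5R,6S)-9-[(2S,3S)-3-(hydroxymethyl)-2-methyloxiran-2-yl]-6-methylnon-1-en-5-ol | C=CCC[C@@H](O)[C@@H](C)CCC[C@]1(C)O[C@H]1CO
F5 | step 8 | (1S)-1-[(2R,6S,7R)-7-(but-3-en-1-yl)-2,6-dimethyloxepan-2-yl]ethane-1,2-diol | C=CCC[C@H]1O[C@](C)(CCC[C@@H]1C)[C@@H](O)CO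
F6 | step 8 | (2R,6S,7R)-7-(but-3-en-1-yl)-2-ethenyl-2,6-dimethyloxepane | C=CCC[C@H]1O[C@](C)(CCC[C@@H]1C)C=C
F0 | step 9 | none | none
F7 | step 14 | (4S,5R,7R,8S,9S,10R)-5,10-epoxy-9-hydroxygermacran-12,8-olide (cis-fused C8 epimer of 20) | O=C1C[C@H]2C[C@H]3O[C@](C)(CCC[C@@H]3C)[C@@H](O)[C@H]2O1
F8 | step 14 | 2-[(1R,2S,3S,4R,6R,7S)-2,3-dihydroxy-1,7-dimethyl-11-oxabicyclo[4.4.1]undecan-4-yl]acetic acid | OC(=O)C[C@H]1C[C@H]2O[C@](C)(CCC[C@@H]2C)[C@@H](O)[C@H]1O
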